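**Retrosynthetic overview**
1. Open pyran ring C of target 7 at the O1–C2 bond, O–C(CH3)2. This gives the 3,5-diprenyl phenol 6, and the C–O bond is made last by dehydrogenative cycloetherification (key step).
2. Remove both prenyl groups of 6. This gives deoxybenzoin 3 and prenyl bromide 4 (twofold nuclear prenylation).
3. Cut the aryl–acyl bond of 3. This gives 5-methoxyresorcinol 1 and 4-hydroxyphenylacetic acid 2, so the methyl ether is bought in.
4. Ring order: aromatic rings A and B are purchased, and ring C is the only ring built, in the final step.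

Assumption: the target has no stereocentre and its ring alkene can only be cis, so it is achiral and the compound drawn is the only form to be made.

**Step 1**
Reactants: 1 5-methoxyresorcinol; 2 4-hydroxyphenylacetic acid
Product: 3 1-(2,4-dihydroxy-6-methoxyphenyl)-2-(4-hydroxyphenyl)ethan-1-one
Conditions: BF3·OEt2 (neat, solvent and Lewis acid catalyst), 80 °C, 2 h; aq NaOAc; crystallisation or chromatography
Reagents that add atoms: none
Why: Friedel–Crafts (Nencki-type) acylation in which BF3 activates acid 2 and the electron-rich ring of 1 reacts at C4/C6 (two equivalent sites between OH and OMe, favoured statistically over C2); the chelated product resists a second acylation, the much less nucleophilic ring of 2 does not compete, and no stereocentre is formed.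

**Step 2**
Reactants: 3 1-(2,4-dihydroxy-6-methoxyphenyl)-2-(4-hydroxyphenyl)ethan-1-one; 4 prenyl bromide (1-bromo-3-methylbut-2-ene, 2.2 equiv)
Product: 6 1-[2,4-dihydroxy-6-methoxy-3,5-bis(3-methylbut-2-en-1-yl)phenyl]-2-(4-hydroxyphenyl)ethan-1-one, via 3-prenyl ketone 5 (not isolated)
Conditions: KOH (2.2 equiv, 1 M aq, added over 3 h so that the pH stays near 9), H2O, 0 °C to rt
Reagents that add atoms: prenyl bromide 4, CC(C)=CCBr
Why: Nuclear C-prenylation (SN2 alkylation of an ambident phenolate), where at pH 9 only the vinylogous-acid 4-OH (pKa about 7.5) is ionised while the ring B phenol (pKa about 10) and the chelated 2-OH stay protonated; water shields the phenolate oxygen, so the soft allylic bromide is taken up at carbon, first at C3 (giving 5) and then at C5, with rearomatisation each time and no stereocentre formed.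

**Step 3 (key step)**
Reactants: 6 1-[2,4-dihydroxy-6-methoxy-3,5-bis(3-methylbut-2-en-1-yl)phenyl]-2-(4-hydroxyphenyl)ethan-1-one
Product: 7 1-[5-hydroxy-7-methoxy-2,2-dimethyl-8-(3-methylbut-2-en-1-yl)-2H-chromen-6-yl]-2-(4-hydroxyphenyl)ethan-1-one
Conditions: Pd(OAc)2 (5 mol %), DMSO (20 mol %), O2 (1 atm), 3 Å MS, toluene, 60 °C
Reagents that add atoms: none
Why: Proposed new method: a chelate-anchored, site-selective aerobic Wacker-type 6-endo cycloetherification in which the 2-hydroxyaryl ketone unit of 6 displaces one acetate and holds divalent palladium as an anionic O,O-chelate, whose free site cis to O2 can be reached only by the alkene of the adjacent C3 prenyl group (a six-membered O–Pd–alkene chelate); the unbound 4-OH then attacks that alkene anti to the metal at its tertiary carbon to form the O–C(CH3)2 bond, β-hydride elimination of the only available (benzylic) hydrogen gives the chromene, and O2 returns zerovalent palladium to the divalent state with water as the only by-product; the C5 prenyl group lies out of reach of the anchored metal, the 2-oxygen is tied up as a ligand, chelation-induced bond fixation (C3=C4 double-bond character) biases the same closure, and no stereocentre is formed; the closest known reaction type is the divalent-palladium-catalysed aerobic oxidative cyclisation of o-allylphenols to 2H-chromenes, which has never been used to distinguish two prenyl groups flanking one phenol.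

**Compound list**
1 | 5-methoxyresorcinol (5-methoxybenzene-1,3-diol) | COc1cc(O)cc(O)c1 | starting material
2 | 4-hydroxyphenylacetic acid | OC(=O)Cc1ccc(O)cc1 | starting material
3 | 1-(2,4-dihydroxy-6-methoxyphenyl)-2-(4-hydroxyphenyl)ethan-1-one | COc1cc(O)cc(O)c1C(=O)Cc1ccc(O)cc1 | intermediate
4 | prenyl bromide (1-bromo-3-methylbut-2-ene) | CC(C)=CCBr | starting material
5 | 1-[2,4-dihydroxy-6-methoxy-3-(3-methylbut-2-en-1-yl)phenyl]-2-(4-hydroxyphenyl)ethan-1-one (3-prenyl ketone) | COc1cc(O)c(CC=C(C)C)c(O)c1C(=O)Cc1ccc(O)cc1 | intermediate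
6 | 1-[2,4-dihydroxy-6-methoxy-3,5-bis(3-methylbut-2-en-1-yl)phenyl]-2-(4-hydroxyphenyl)ethan-1-one | COc1c(CC=C(C)C)c(O)c(CC=C(C)C)c(O)c1C(=O)Cc1ccc(O)cc1 | intermediate
7 | 1-[5-hydroxy-7-methoxy-2,2-dimethyl-8-(3-methylbut-2-en-1-yl)-2H-chromen-6-yl]-2-(4-hydroxyphenyl)ethan-1-one (achiral) | COc1c(CC=C(C)C)c2c(c(O)c1C(=O)Cc1ccc(O)cc1)C=CC(C)(C)O2 | target

**Step count**
Total steps: 3. Longest linear sequence: 3. No protecting groups are used.

**Steps most likely to fail**

**Step 3 (the new step).**
- Risks: the catalyst may rest as an inert bis-chelate. Unanchored palladium may activate the C5 prenyl group and give the isomeric chromene. A 5-exo closure may give an isopropenyl dihydrobenzofuran.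
- The fallback uses known chemistry, sets out from 3 and comes back at 7. It builds ring C before the second prenyl group exists, so there is nothing left to distinguish.
- Ketone 3 is condensed with 3-methylbut-2-enal (ethylenediammonium diacetate 10 mol %, toluene, reflux). Knoevenagel-type attack at C3 and oxa-6π closure onto the free 4-OH give 1-(5-hydroxy-7-methoxy-2,2-dimethyl-2H-chromen-6-yl)-2-(4-hydroxyphenyl)ethan-1-one F1.
- The only non-chelated phenol is capped (MOMCl, iPr2NEt, CH2Cl2, 0 °C) to give 1-(5-hydroxy-7-methoxy-2,2-dimethyl-2H-chromen-6-yl)-2-[4-(methoxymethoxy)phenyl]ethan-1-one F2.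
- The chelated 5-OH is O-prenylated (4, K2CO3, DMF, 60 °C) to give 1-[7-methoxy-2,2-dimethyl-5-(3-methylbut-2-en-1-yloxy)-2H-chromen-6-yl]-2-[4-(methoxymethoxy)phenyl]ethan-1-one F3.
- Heating (N,N-diethylaniline, 190 °C) triggers the para-Claisen–Cope sequence. Both ortho positions are blocked, so an unrearranged prenyl group is delivered to C8, giving 1-[5-hydroxy-7-methoxy-2,2-dimethyl-8-(3-methylbut-2-en-1-yl)-2H-chromen-6-yl]-2-[4-(methoxymethoxy)phenyl]ethan-1-one F4.
- HCl in MeOH at 40 °C removes the acetal and gives 7.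

**Step 2.**
- Risks: O-alkylation at the 4-OH or 4'-OH, geminal 3,3-diprenylation with dearomatisation, and stalling at 5.
- The fallback sets out from 3 and comes back at 6. It replaces phenolate alkylation with halogenation and cross-coupling.
- NIS (2.05 equiv, MeCN, 0 °C) iodinates the two free positions of the far more activated ring A to give 1-(2,4-dihydroxy-3,5-diiodo-6-methoxyphenyl)-2-(4-hydroxyphenyl)ethan-1-one F5.
- A twofold Stille coupling with tributyl(3-methylbut-2-en-1-yl)stannane (Pd(PPh3)4, DMF, 90 °C) places both linear prenyl groups and gives 6.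

**Step 1.**
- Risk: attack at C2 of 1 gives the 2,6-dihydroxy-4-methoxy regioisomer, which can consume a large share of the material.
- The fallback sets out from 2 and comes back at 3. It removes the regiochemical question by using threefold-symmetric phloroglucinol (Oc1cc(O)cc(O)c1).
- Acylation of phloroglucinol with 2 in BF3·OEt2 gives 2-(4-hydroxyphenyl)-1-(2,4,6-trihydroxyphenyl)ethan-1-one F6.
- MOMCl (3.3 equiv, iPr2NEt, CH2Cl2) caps every hydroxyl except the one held in the chelate, giving 1-[2-hydroxy-4,6-bis(methoxymethoxy)phenyl]-2-[4-(methoxymethoxy)phenyl]ethan-1-one F7.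
- MeI and K2CO3 in refluxing acetone methylate the remaining hydroxyl, giving 1-[2-methoxy-4,6-bis(methoxymethoxy)phenyl]-2-[4-(methoxymethoxy)phenyl]ethan-1-one F8.
- HCl in MeOH at 50 °C removes the three acetals and gives 3.

**Further compounds**
F1 | step 3 | 1-(5-hydroxy-7-methoxy-2,2-dimethyl-2H-chromen-6-yl)-2-(4-hydroxyphenyl)ethan-1-one | COc1cc2c(c(O)c1C(=O)Cc1ccc(O)cc1)C=CC(C)(C)O2
F2 | step 3 | 1-(5-hydroxy-7-methoxy-2,2-dimethyl-2H-chromen-6-yl)-2-[4-(methoxymethoxy)phenyl]ethan-1-one | COc1cc2c(c(O)c1C(=O)Cc1ccc(OCOC)cc1)C=CC(C)(C)O2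
F3 | step 3 | 1-[7-methoxy-2,2-dimethyl-5-(3-methylbut-2-en-1-yloxy)-2H-chromen-6-yl]-2-[4-(methoxymethoxy)phenyl]ethan-1-one | COc1cc2c(c(OCC=C(C)C)c1C(=O)Cc1ccc(OCOC)cc1)C=CC(C)(C)O2
F4 | step 3 | 1-[5-hydroxy-7-methoxy-2,2-dimethyl-8-(3-methylbut-2-en-1-yl)-2H-chromen-6-yl]-2-[4-(methoxymethoxy)phenyl]ethan-1-one | COc1c(CC=C(C)C)c2c(c(O)c1C(=O)Cc1ccc(OCOC)cc1)C=CC(C)(C)O2
F5 | step 2 | 1-(2,4-dihydroxy-3,5-diiodo-6-methoxyphenyl)-2-(4-hydroxyphenyl)ethan-1-one | COc1c(I)c(O)c(I)c(O)c1C(=O)Cc1ccc(O)cc1
F6 | step 1 | 2-(4-hydroxyphenyl)-1-(2,4,6-trihydroxyphenyl)ethan-1-one | Oc1ccc(CC(=O)c2c(O)cc(O)cc2O)cc1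
F7 | step 1 | 1-[2-hydroxy-4,6-bis(methoxymethoxy)phenyl]-2-[4-(methoxymethoxy)phenyl]ethan-1-one | COCOc1ccc(CC(=O)c2c(O)cc(OCOC)cc2OCOC)cc1
F8 | step 1 | 1-[2-methoxy-4,6-bis(methoxymethoxy)phenyl]-2-[4-(methoxymethoxy)phenyl]ethan-1-one | COCOc1ccc(CC(=O)c2c(OC)cc(OCOC)cc2OCOC)cc1
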